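**Remark (assumption).** The target has no stereocentre and no stereogenic double bond (both prenyl groups end in CMe2, the ring-D double bond is endocyclic). It is achiral, so "single enantiomer" needs no stereocontrol. The structure is taken as drawn: pyran oxygen on C3′ and vinyl carbon on C4′ of ring B.

## Analysis of the target

The target is a flavonol. Rings A and C form a 4H-chromen-4-one with OH on C3, C5 and C7, and C2 carries C7 of a 2,2-dimethyl-2H-chromene (benzene ring B fused to pyran ring D, vinyl carbon para to C2). Ring A is hexasubstituted: C5–OH, C6–prenyl, C7–OH, C8–prenyl, C8a–O1 and C4a–C4. It is therefore a 2,4-diprenylphloroglucinol in which C4a is the only carbon bearing neither oxygen nor prenyl, and C4a lies between two oxygen-bearing carbons (C5 and C8a) that are equivalent until ring C is closed. There is no stereochemistry to set. The sensitive groups are: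

- two ortho-prenylphenol units (C5–OH/C6 and C7–OH/C6,C8), which close to 2,2-dimethylchromans under acid and react with electrophilic oxidants and halogens;
- the styrene-type double bond of ring D;
- the 3-hydroxy-γ-pyrone enol, which is cleaved by base and air;
- the electron-rich ring A.

The difficulty is to reach the flavonol oxidation level at C2/C3/C4 on a crowded ring A without electrophilic oxidants or strong acid. In addition, the oxygen on C5 (C6′ of a chalcone precursor) is known to divert oxidative chalcone cyclisation towards five-membered closure.

## Retrosynthetic reasoning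

**17 from 16.** The last cut is the O–CH2 bond of a methoxymethyl acetal on O3. One protecting group is needed because the C3 oxygen has to travel through an enolate and a ketene. An acetal on an enolic oxygen leaves under mild acid, and the three phenols of ring A stay free throughout.

**16 from 4 and 13 (key disconnection).** Ring C is cut across C4–C4a and O1–C2. This separates the whole hexasubstituted ring A, as symmetric 4, from a three-carbon unit in 13 that already carries ring B/D, the C3 oxygen and the correct oxidation level at every carbon. The cut is placed here because C4a is the only free carbon of 4 and O1/O5 are equivalent, so neither the C–C nor the C–O bond formation has a regiochemical alternative. The forward reaction must acylate C6 of 4 and close the pyranone without acid, base or oxidant.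

**13 from 9 and 11.** The bond between the ketone carbon (later C2) and the oxygenated α-carbon (later C3) is cut: a crossed Claisen condensation of a non-enolisable aryl ester with a glycolate enolate. This brings in the C3 oxygen as part of a commercial C2 building block instead of by oxidation.

**9 from 5 and 6.** Ring D is cut at C3–C4 and O1–C2 of the chromene. An isobutenyl nucleophile adds to a salicylaldehyde, and dehydration to ortho-quinone methide 8 followed by oxa-6π-electrocyclisation closes the pyran. The aldehyde carbon of 5 becomes chromene C4 and the ester sits para to it, so only the 7-carboxylate can form. A propargyl-ether or enal annulation of a meta-substituted phenol would not give this control.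

**11 from 10.** O-Alkylation of the glycolate hydroxyl installs the acetal.

**4 from 1 and 2.** The two aryl–CH2 bonds are cut. Because all three ring carbons of 1 are equivalent, the second C-alkylation of 3 at either remaining carbon gives the same 2,4-isomer, so a one-step double C-prenylation is acceptable at the very start.

## Alternatives that were turned down

**Alternative 1:** the textbook route. Disconnection at C2–C3 (aldol) and at O1–C2 with C3–OH (oxidative cyclisation). The forward key step is the Algar–Flynn–Oyamada oxidation of 2′-hydroxychalcone A1, itself made by Claisen–Schmidt condensation of a protected A-ring ketone with a B-ring aldehyde. It was turned down for three reasons.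
- A1 carries an oxygen substituent on C6′ (the later O5). With both ortho positions of the aroyl group occupied the enone is twisted out of the arene plane, and the phenoxide then closes 5-exo at Cα, giving aurone A2 instead of the flavonol.
- Ring B has only a meta oxygen and a para vinyl group, so it offers little benzylic stabilisation to favour attack at Cβ.
- The three phenols must be differentiated (two acetals put on and taken off) and ring A must be acetylated as well as prenylated. The route would need eight or more steps, with its main risk in a late step that has no regiochemical safeguard.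

**Alternative 2:** disconnection at C2–C3 by O→C aroyl transfer. The forward key step is the Baker–Venkataraman rearrangement of aryl ester A3, followed by acid cyclodehydration. It was turned down on step economy and compatibility.
- A3 needs an ω-oxygenated, diprenylated, selectively protected phloroacetophenone. Its ω-oxygen can only come from a Hoesch acylation (strong acid, so before prenylation) or from α-halogenation (incompatible with the prenyl double bonds).
- One ortho phenol must be esterified selectively in the presence of the others.
- The route reaches the same 1,3-diketone oxidation level as intermediate 15, but only after about five more linear steps on the A-ring fragment.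

**Alternative 3:** the biomimetic order. The two aryl–CH2 bonds C6–C1″ and C8–C1‴ are cut last, and the forward key step is a double C-prenylation of flavonol A4, copying the prenyltransferase step. It was turned down for four reasons.
- In A4 ring A is a vinylogous acid. The O7 phenoxide is delocalised into C4=O and is a poor carbon nucleophile, so alkylation at O7 and O3 competes and mono-, di- and regio-isomers are expected.
- Acid-promoted prenyl-cation variants would attack ring D and close chromans.
- Sigmatropic variants fail on structure: a 7-O-prenyl ether can only shift ortho with allyl inversion (giving a 1,1-dimethylallyl group), and a shift from chelated O5 would serve only one of the two positions.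
- A4 itself would still have to be made by Alternative 1 or 2, so the route would contain two uncertain stages.

Key step: step 5

## Route

**Step 1**
Reactants: 1 phloroglucinol (benzene-1,3,5-triol); 2 prenyl bromide (1-bromo-3-methylbut-2-ene)
Product: 4 2,4-bis(3-methylbut-2-en-1-yl)benzene-1,3,5-triol (2,4-diprenylphloroglucinol), via mono-prenyl triol 3 (not isolated)
Conditions: 2 (2.1 equiv), KOH (2.2 equiv), H2O, 0 °C → rt, Ar; then 1 M HCl to pH 4; chromatography
Reagents that add atoms: none
Why: The ambident phloroglucinolate is alkylated at carbon in water (SN2 on the allylic bromide; solvation of the oxygens disfavours O-alkylation), and since all ring carbons of 1 are equivalent, alkylation of 3 at either remaining carbon gives the same 2,4-isomer; tri- and gem-dialkylated by-products should be separable.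

**Step 2**
Reactants: 5 methyl 4-formyl-3-hydroxybenzoate; 6 2-methylprop-1-en-1-ylmagnesium bromide
Product: 9 methyl 2,2-dimethyl-2H-chromene-7-carboxylate, via allylic alcohol 7 (not isolated), via ortho-quinone methide 8 (not isolated)
Conditions: 6 (2.3 equiv), THF, −78 → −30 °C; aqueous work-up (pH 6–7); then PPTS (5 mol %), PhMe, 90 °C
Reagents that add atoms: none
Why: The first equivalent of 6 deprotonates the phenol and the second adds to the aldehyde, which is far more reactive than the aryl ester at low temperature; the ortho-hydroxy benzylic allylic alcohol 7 then loses water to ortho-quinone methide 8, which closes by thermal oxa-6π-electrocyclisation, with regiochemistry fixed by the substitution pattern of 5.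

**Step 3**
Reactants: 10 methyl glycolate (methyl 2-hydroxyacetate)
Product: 11 methyl 2-(methoxymethoxy)acetate
Conditions: MOMCl (1.2 equiv), i-Pr2NEt (1.5 equiv), CH2Cl2, 0 °C → rt
Reagents that add atoms: chloromethyl methyl ether (MOMCl), COCCl
Why: Standard acetalisation of a primary alcohol; the methoxymethyl ether is inert to LDA and to neutral heat and, unlike a silyl or acyl group, cannot migrate between the two oxygens of the later enediol system.

**Step 4**
Reactants: 11 methyl 2-(methoxymethoxy)acetate; 9 methyl 2,2-dimethyl-2H-chromene-7-carboxylate
Product: 13 methyl 3-(2,2-dimethyl-2H-chromen-7-yl)-2-(methoxymethoxy)-3-oxopropanoate (racemic), via lithium enolate 12 (not isolated)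
Conditions: 11 (2.2 equiv), LDA (2.3 equiv), THF, −78 °C; then 9 (1.0 equiv), −78 → −15 °C; AcOH quench at −78 °C
Reagents that add atoms: none
Why: Crossed Claisen condensation: 11 is fully enolised before the non-enolisable aryl ester 9 is added, and the acidic C–H of product 13 consumes the second equivalent of enolate, which drives the equilibrium; the stereocentre of 13 is lost in step 5.

**Step 5**
Reactants: 4 2,4-bis(3-methylbut-2-en-1-yl)benzene-1,3,5-triol; 13 methyl 3-(2,2-dimethyl-2H-chromen-7-yl)-2-(methoxymethoxy)-3-oxopropanoate
Product: 16 2-(2,2-dimethyl-2H-chromen-7-yl)-5,7-dihydroxy-3-(methoxymethoxy)-6,8-bis(3-methylbut-2-en-1-yl)-4H-chromen-4-one, via aroylketene 14 (not isolated), via aryl 1,3-diketone 15 (not isolated)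
Conditions: 13 (1.3 equiv), PhNEt2 (ca. 2 M), Ar, microwave, 210–220 °C, 10–20 min, open vessel (MeOH and H2O leave); EtOAc, cold 1 M HCl wash
Reagents that add atoms: none
Why: On heating, the enol of 13 loses methanol through a six-membered transition state to give aroyl(alkoxy)ketene 14. Ketene 14 acylates 4: O-acylation is reversible at this temperature because aryl β-keto esters re-form the ketene, whereas attack by C6 of 4 (the only unsubstituted ring carbon, reacting like the enol of a cyclohexane-1,3,5-trione) becomes irreversible on re-aromatisation to the chelated ortho-hydroxyaryl 1,3-diketone 15. Ring C then closes by 6-exo-trig addition of an ortho-OH of 15 to the ring-B ketone carbonyl (O1–C2 bond), and loss of water gives the γ-pyrone 16. The closest known reaction is the Mentzer pyrone synthesis, the uncatalysed thermal condensation of phloroglucinol and C-alkylphloroglucinols with α-substituted aroylacetates to 3-substituted 5,7-dihydroxyflavones, including its short microwave variant. No stereocentre is formed, and the racemic centre of 13 becomes sp2. The step needs C- over O-acylation and chromone over coumarin closure: the first is thermodynamic, and the second follows because without acid the aryl ketone is too weak an electrophile for ring C–C bond formation while the ketene carbon is not. Regiochemistry cannot arise, because C6 is the only free carbon of 4 and its two flanking hydroxyls are equivalent, so either closure gives the 5,7-dihydroxy-6,8-diprenyl pattern. The medium is neutral to weakly basic, non-oxidising and the heating is short; ortho-prenylphenols and 2,2-dimethylchromenes are themselves formed in sigmatropic rearrangements run at 180–220 °C in this solvent, which is the basis for expecting them to survive.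

**Step 6**
Reactants: 16 2-(2,2-dimethyl-2H-chromen-7-yl)-5,7-dihydroxy-3-(methoxymethoxy)-6,8-bis(3-methylbut-2-en-1-yl)-4H-chromen-4-one
Product: 17 2-(2,2-dimethyl-2H-chromen-7-yl)-3,5,7-trihydroxy-6,8-bis(3-methylbut-2-en-1-yl)-4H-chromen-4-one
Conditions: HCl (ca. 0.5 M, from AcCl) in MeOH/THF 1:1, 30–40 °C, Ar; NaHCO3 quench as soon as 16 is consumed
Reagents that add atoms: none
Why: Acid-catalysed transacetalisation to methanol; the acetal sits on an enolic oxygen (a good leaving group, chelated to C4=O once freed) and should be cleaved under dilute, mild conditions of the kind under which ortho-prenylphenols and 2,2-dimethylchromenes are usually carried through MOM removals unchanged.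

## Compound list

1 | phloroglucinol (benzene-1,3,5-triol) | Oc1cc(O)cc(O)c1 | starting material
2 | prenyl bromide (1-bromo-3-methylbut-2-ene) | CC(C)=CCBr | starting material
3 | 2-(3-methylbut-2-en-1-yl)benzene-1,3,5-triol (formed in situ) | CC(C)=CCc1c(O)cc(O)cc1O | intermediate
4 | 2,4-bis(3-methylbut-2-en-1-yl)benzene-1,3,5-triol | CC(C)=CCc1c(O)cc(O)c(CC=C(C)C)c1O | intermediate
5 | methyl 4-formyl-3-hydroxybenzoate | COC(=O)c1ccc(C=O)c(O)c1 | starting material
6 | 2-methylprop-1-en-1-ylmagnesium bromide | CC(C)=C[Mg]Br | starting material
7 | methyl 3-hydroxy-4-(1-hydroxy-3-methylbut-2-en-1-yl)benzoate (racemic, formed in situ) | COC(=O)c1ccc(C(O)C=C(C)C)c(O)c1 | intermediate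
8 | methyl 4-(3-methylbut-2-en-1-ylidene)-3-oxocyclohexa-1,5-diene-1-carboxylate (ortho-quinone methide, formed in situ) | COC(=O)C1=CC(=O)C(=CC=C(C)C)C=C1 | intermediate
9 | methyl 2,2-dimethyl-2H-chromene-7-carboxylate | COC(=O)c1ccc2C=CC(C)(C)Oc2c1 | intermediate
10 | methyl glycolate (methyl 2-hydroxyacetate) | COC(=O)CO | starting material
11 | methyl 2-(methoxymethoxy)acetate | COCOCC(=O)OC | intermediate
12 | lithium 1-methoxy-2-(methoxymethoxy)ethen-1-olate (formed in situ) | [Li+].COCOC=C([O-])OC | intermediate
13 | methyl 3-(2,2-dimethyl-2H-chromen-7-yl)-2-(methoxymethoxy)-3-oxopropanoate (racemic) | COCOC(C(=O)OC)C(=O)c1ccc2C=CC(C)(C)Oc2c1 | intermediate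
14 | (2,2-dimethyl-2H-chromene-7-carbonyl)(methoxymethoxy)ketene (formed in situ) | COCOC(=C=O)C(=O)c1ccc2C=CC(C)(C)Oc2c1 | intermediate
15 | 1-(2,2-dimethyl-2H-chromen-7-yl)-2-(methoxymethoxy)-3-[2,4,6-trihydroxy-3,5-bis(3-methylbut-2-en-1-yl)phenyl]propane-1,3-dione (racemic, formed in situ) | CC(C)=CCc1c(O)c(CC=C(C)C)c(O)c(C(=O)C(OCOC)C(=O)c2ccc3C=CC(C)(C)Oc3c2)c1O | intermediate
16 | 2-(2,2-dimethyl-2H-chromen-7-yl)-5,7-dihydroxy-3-(methoxymethoxy)-6,8-bis(3-methylbut-2-en-1-yl)-4H-chromen-4-one | CC(C)=CCc1c(O)c(CC=C(C)C)c2oc(-c3ccc4c(c3)OC(C)(C)C=C4)c(OCOC)c(=O)c2c1O | intermediate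
17 | 2-(2,2-dimethyl-2H-chromen-7-yl)-3,5,7-trihydroxy-6,8-bis(3-methylbut-2-en-1-yl)-4H-chromen-4-one | CC(C)=CCc1c(O)c(CC=C(C)C)c2oc(-c3ccc4c(c3)OC(C)(C)C=C4)c(O)c(=O)c2c1O | target

## Step count and risk

Total: 6 steps. Longest linear sequence: 4 steps (5 → 9 → 13 → 16 → 17; steps 2, 4, 5, 6). Steps 1 and 3 are single-step side branches.

**Step 5 (key step).** The most likely failure is thermal addition of a phenolic O–H across a neighbouring prenyl double bond (chroman formation) at the temperature needed to generate the ketene. Other possibilities are stalling at the reversible O-acyl stage, premature loss of the acetal, and capture of a transiently ring-opened chromene by the very nucleophilic ring of 4. The fallback builds the same diketone stepwise at low temperature. It sets out from 4, 11 and 9 and comes back at 17.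
- Compound 4 would be converted with MOMCl/NaH into 1,3,5-tris(methoxymethoxy)-2,4-bis(3-methylbut-2-en-1-yl)benzene F1.
- Ester 11 would be converted with MeNH(OMe)·HCl/i-PrMgCl into the Weinreb amide N-methoxy-2-(methoxymethoxy)-N-methylacetamide F2.
- Ortho-lithiation of F1 (n-BuLi, THF, 0 °C) at its single ring C–H, which lies between two acetal oxygens, and acylation with F2 should give the aryl ketone 2-(methoxymethoxy)-1-[2,4,6-tris(methoxymethoxy)-3,5-bis(3-methylbut-2-en-1-yl)phenyl]ethan-1-one F3.
- The lithium enolate of F3 (LiHMDS) would be acylated with ester 9 to give the protected 1,3-diketone F4.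
- Dilute HCl in MeOH would remove the four acetals and close ring C by cyclodehydration to 17.

**Step 1.** Over-alkylation to tri-prenylated and geminally dialkylated (dearomatised) material and some O-alkylation are likely, and could make isolation of 4 inefficient. The fallback replaces statistical alkylation by directed metalation. It sets out from 1 and comes back at 4.
- Compound 1 would be converted into 1,3,5-tris(methoxymethoxy)benzene F5.
- Lithiation (n-BuLi, THF) and alkylation with 2 (CuI catalysis) would give 1,3,5-tris(methoxymethoxy)-2-(3-methylbut-2-en-1-yl)benzene F6.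
- A second lithiation/alkylation at either of the two equivalent remaining positions would give the tris-acetal F1 already described in the fallback to step 5.
- Dilute methanolic HCl would return 4.

**Step 2.** The Grignard reagent may also add to the methyl ester if the temperature rises, and the acid used for dehydration may oligomerise the chromene. The fallback avoids a carbanion and acid altogether. It sets out from 5 and comes back at 9. A borono-Mannich (Petasis) condensation of 5 with 2-methylprop-1-en-1-ylboronic acid and dibenzylamine in dioxane would give the aminophenol methyl 4-[1-(dibenzylamino)-3-methylbut-2-en-1-yl]-3-hydroxybenzoate F7. At 90 °C F7 expels the amine to give ortho-quinone methide 8, which electrocyclises to 9.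

**Step 4.** Enolate 12 may decompose (ketene formation, self-condensation) on warming before it has acylated the conjugated, weakly electrophilic aryl ester. The fallback replaces the ester electrophile by an aldehyde. It sets out from 9 and 11 and comes back at 13.
- DIBAL-H would reduce 9 to (2,2-dimethyl-2H-chromen-7-yl)methanol F8.
- MnO2 would oxidise F8 to 2,2-dimethyl-2H-chromene-7-carbaldehyde F9.
- Aldol addition of 12 to F9 at −78 °C would give methyl 3-(2,2-dimethyl-2H-chromen-7-yl)-3-hydroxy-2-(methoxymethoxy)propanoate F10.
- Dess–Martin oxidation of F10 would give 13.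

**Step 6.** Acid may add O5–H or O7–H across a prenyl double bond, or hydrate or oligomerise ring D, faster than the acetal is cleaved. The fallback changes the protecting group so that the last step uses fluoride. It sets out from 9 and 4 and comes back at 17.
- Crossed Claisen condensation of 9 with the lithium enolate of commercial ethyl 2-[(tert-butyldimethylsilyl)oxy]acetate would give ethyl 2-[(tert-butyldimethylsilyl)oxy]-3-(2,2-dimethyl-2H-chromen-7-yl)-3-oxopropanoate F11.
- The thermal annulation of step 5 with 4 would give the 3-O-silyl flavone F12.
- TBAF buffered with AcOH at 0 °C would release 17.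

## Further compounds

F1 | step 5 | 1,3,5-tris(methoxymethoxy)-2,4-bis(3-methylbut-2-en-1-yl)benzene | CC(C)=CCc1c(OCOC)cc(OCOC)c(CC=C(C)C)c1OCOC
F2 | step 5 | N-methoxy-2-(methoxymethoxy)-N-methylacetamide | COCOCC(=O)N(C)OC
F3 | step 5 | 2-(methoxymethoxy)-1-[2,4,6-tris(methoxymethoxy)-3,5-bis(3-methylbut-2-en-1-yl)phenyl]ethan-1-one | COCOCC(=O)c1c(OCOC)c(CC=C(C)C)c(OCOC)c(CC=C(C)C)c1OCOC
F4 | step 5 | 1-(2,2-dimethyl-2H-chromen-7-yl)-2-(methoxymethoxy)-3-[2,4,6-tris(methoxymethoxy)-3,5-bis(3-methylbut-2-en-1-yl)phenyl]propane-1,3-dione (racemic) | COCOC(C(=O)c1ccc2C=CC(C)(C)Oc2c1)C(=O)c1c(OCOC)c(CC=C(C)C)c(OCOC)c(CC=C(C)C)c1OCOC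
F5 | step 1 | 1,3,5-tris(methoxymethoxy)benzene | COCOc1cc(OCOC)cc(OCOC)c1
F6 | step 1 | 1,3,5-tris(methoxymethoxy)-2-(3-methylbut-2-en-1-yl)benzene | CC(C)=CCc1c(OCOC)cc(OCOC)cc1OCOC
F7 | step 2 | methyl 4-[1-(dibenzylamino)-3-methylbut-2-en-1-yl]-3-hydroxybenzoate (racemic) | COC(=O)c1ccc(C(C=C(C)C)N(Cc2ccccc2)Cc2ccccc2)c(O)c1
F8 | step 4 | (2,2-dimethyl-2H-chromen-7-yl)methanol | OCc1ccc2C=CC(C)(C)Oc2c1
F9 | step 4 | 2,2-dimethyl-2H-chromene-7-carbaldehyde | O=Cc1ccc2C=CC(C)(C)Oc2c1
F10 | step 4 | methyl 3-(2,2-dimethyl-2H-chromen-7-yl)-3-hydroxy-2-(methoxymethoxy)propanoate (mixture of racemic diastereomers) | COCOC(C(=O)OC)C(O)c1ccc2C=CC(C)(C)Oc2c1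
F11 | step 6 | ethyl 2-[(tert-butyldimethylsilyl)oxy]-3-(2,2-dimethyl-2H-chromen-7-yl)-3-oxopropanoate (racemic) | CCOC(=O)C(O[Si](C)(C)C(C)(C)C)C(=O)c1ccc2C=CC(C)(C)Oc2c1
F12 | step 6 | 3-[(tert-butyldimethylsilyl)oxy]-2-(2,2-dimethyl-2H-chromen-7-yl)-5,7-dihydroxy-6,8-bis(3-methylbut-2-en-1-yl)-4H-chromen-4-one | CC(C)=CCc1c(O)c(CC=C(C)C)c2oc(-c3ccc4c(c3)OC(C)(C)C=C4)c(O[Si](C)(C)C(C)(C)C)c(=O)c2c1O
A1 | alternative 1 | (E)-3-(2,2-dimethyl-2H-chromen-7-yl)-1-[2-hydroxy-4,6-bis(methoxymethoxy)-3,5-bis(3-methylbut-2-en-1-yl)phenyl]prop-2-en-1-one | CC(C)=CCc1c(OCOC)c(CC=C(C)C)c(O)c(C(=O)/C=C/c2ccc3C=CC(C)(C)Oc3c2)c1OCOC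
A2 | alternative 1 | (Z)-2-[(2,2-dimethyl-2H-chromen-7-yl)methylidene]-4,6-bis(methoxymethoxy)-5,7-bis(3-methylbut-2-en-1-yl)-1-benzofuran-3(2H)-one | CC(C)=CCc1c(OCOC)c(CC=C(C)C)c2O/C(=C\c3ccc4C=CC(C)(C)Oc4c3)C(=O)c2c1OCOC
A3 | alternative 2 | 2-[2-(methoxymethoxy)acetyl]-3,5-bis(methoxymethoxy)-4,6-bis(3-methylbut-2-en-1-yl)phenyl 2,2-dimethyl-2H-chromene-7-carboxylate | COCOCC(=O)c1c(OC(=O)c2ccc3C=CC(C)(C)Oc3c2)c(CC=C(C)C)c(OCOC)c(CC=C(C)C)c1OCOC
A4 | alternative 3 | 2-(2,2-dimethyl-2H-chromen-7-yl)-3,5,7-trihydroxy-4H-chromen-4-one | O=c1c(O)c(-c2ccc3C=CC(C)(C)Oc3c2)oc2cc(O)cc(O)c12
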